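Each 2-pyranone is cut at C5–C6 and at the lactone O1–C2 bond, so that C6 is an acyl carbon on a quaternary cyclobutane carbon and C2–C5, with the 3-methyl and 4-methoxy groups, come from one 3-methoxy-2-methylbutenoate. The key step exploits this C6-acyl/C5-nucleophile pairing twice: two lithium dienolates add through their γ-carbons to a meso bis(Weinreb amide), forming both C5–C6 bonds and uniting three fragments. The precursor is the cis,anti,cis cyclobutane from the maleic/dimethylmaleic anhydride photodimer, with the CH-carboxyls as tert-butyl esters and the quaternary carboxyls as N-methoxy-N-methylamides, made by ester transamidation so that no acid next to an amide is ever activated.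

Key step: step 7

Remark: pyranone atoms are numbered as in 2H-pyran-2-one (O1, carbonyl C2, C6 bound to the cyclobutane); the target and all cyclobutane intermediates are meso except 4 and 6, which come from opening a meso anhydride at one carbonyl and are racemic (one enantiomer drawn).
Remark: in the twofold steps 5, 7, 8 and 9 both equivalent arms react in one flask; the half-converted species are not counted as separate intermediates.

Step 1
Reactants: 1 maleic anhydride; 2 2,3-dimethylmaleic anhydride
Product: 3 (1R,2S,3R,4S)-1,2-dimethylcyclobutane-1,2,3,4-tetracarboxylic 1,2:3,4-dianhydride (cis,anti,cis; meso)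
Conditions: hν (Hg lamp, Pyrex filter), Ph2CO (cat.), EtOAc, 20 °C; 1 (3 equiv)
Reagents that add atoms: none
Why: Triplet-sensitised [2+2] photocycloaddition of two cyclic alkenes, in which each ring fusion must be cis because both alkenes are held in five-membered rings and the 1,4-biradical should close with the two anhydride rings on opposite faces (cis,anti,cis, as in the maleic anhydride photodimers), which sets all four stereocentres of the target in their relative sense; 1 is used in excess so that 2 is consumed mainly in the cross reaction, and the homodimers should be removable by fractional crystallisation.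

Step 2
Reactants: 3 cis,anti,cis-dianhydride
Product: 4 mono-tert-butyl ester of 3, i.e. 4-(tert-butoxycarbonyl)-2,3-dimethylcyclobutane-1,2,3-tricarboxylic acid 2,3-anhydride (CH–CH anhydride opened to cis CO2tBu/CO2H, CMe–CMe anhydride intact; racemic)
Conditions: tBuOH, 4-(dimethylamino)pyridine (0.3 equiv), PhMe, 80 °C
Reagents that add atoms: tert-butanol, CC(C)(C)O
Why: Alcoholysis of a cyclic anhydride under nucleophilic catalysis by 4-(dimethylamino)pyridine, in which the bulky alcohol can reach only the carbonyls on the CH carbons (those of the other anhydride are neopentyl-type) and ring opening breaks no bond to a stereocentre.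

Step 3
Reactants: 4 mono-tert-butyl ester
Product: 5 di-tert-butyl (1R,2S,3R,4S)-3,4-dimethylcyclobutane-1,2,3,4-tetracarboxylate 3,4-anhydride (meso; esters cis to each other and to both methyl groups, anhydride on the opposite face)
Conditions: Cl3CC(=NH)OtBu, CH2Cl2–cyclohexane, 25 °C
Reagents that add atoms: tert-butyl 2,2,2-trichloroacetimidate, CC(C)(C)OC(=N)C(Cl)(Cl)Cl
Why: tert-Butylation of a carboxylic acid by a trichloroacetimidate (the acid protonates the imidate and the carboxylate captures the tert-butyl cation), so the carboxyl carbon never becomes an acyl donor and can neither reclose to the anhydride nor epimerise.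

Step 4
Reactants: 5 di-tert-butyl ester anhydride
Product: 7 1,2-di-tert-butyl 3,4-dimethyl (1R,2S,3R,4S)-3,4-dimethylcyclobutane-1,2,3,4-tetracarboxylate (meso), via hemiester acid 6 (not isolated)
Conditions: MeOH, 4-(dimethylamino)pyridine (cat.), PhMe, 60 °C; then Me3SiCHN2, 0 → 25 °C
Reagents that add atoms: methanol, CO; trimethylsilyldiazomethane, C[Si](C)(C)C=[N+]=[N-]
Why: Methanolysis of the hindered anhydride by a small nucleophile followed by diazoalkane esterification of the liberated acid at oxygen, again without acyl activation, so the ring cannot re-form and the cis-diester on the CH carbons meets no strong base.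

Step 5
Reactants: 7 mixed tetraester
Product: 8 di-tert-butyl (1R,2S,3R,4S)-3,4-bis[methoxy(methyl)carbamoyl]-3,4-dimethylcyclobutane-1,2-dicarboxylate (meso; amides cis to each other, trans to the two esters and the two methyl groups)
Conditions: MeNHOMe·HCl, iPrMgCl (2 equiv per amine salt), THF, −20 → 25 °C
Reagents that add atoms: N,O-dimethylhydroxylamine hydrochloride, CNOC.Cl
Why: Ester-to-Weinreb-amide transamidation by the magnesium amide ClMgN(OMe)Me made in the flask, in which the reacting carbonyls carry no α-hydrogen, the tert-butyl esters resist aminolysis and no free Grignard reagent remains to add to the new amides; making both amides from esters avoids an activated acid beside an amide, which in this tetrasubstituted succinic array would collapse back to the anhydride.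

Step 6
Reactants: 9 methyl 2-methylacetoacetate
Product: 11 methyl (E)-3-methoxy-2-methylbut-2-enoate, via dimethyl ketal 10 (not isolated)
Conditions: HC(OMe)3, H2SO4 (cat.), MeOH, 25 °C; then distil (−MeOH)
Reagents that add atoms: trimethyl orthoformate, COC(OC)OC
Why: Acid-catalysed ketalisation by the orthoester followed by acid-catalysed thermal loss of methanol gives the conjugated enol ether, and equilibration under these conditions should favour the E isomer (methoxy trans to the ester), which is purified by distillation.

Step 7
Reactants: 8 bis(Weinreb amide); 11 methyl (E)-3-methoxy-2-methylbut-2-enoate (5 equiv)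
Product: 14 di-tert-butyl (1R,2S,3R,4S)-3,4-bis[(3E)-3,5-dimethoxy-4-methyl-5-oxopent-3-enoyl]-3,4-dimethylcyclobutane-1,2-dicarboxylate, via lithium dienolate 12 (not isolated), via dilithium bis(hemiaminal alkoxide) 13 (not isolated)
Conditions: LiN(iPr)2 (4.8 equiv), THF, −78 °C; then 8, −78 → −30 °C; AcOH, −78 °C
Reagents that add atoms: none
Why: LiN(iPr)2 removes a proton from the C4 methyl of 11 (cis to the ester, so the carbonyl-bound base reaches it) to give the cross-conjugated lithium dienolate 12, whose terminal CH2 adds to each amide carbonyl of 8; the lithium hemiaminal alkoxides are held as five-membered N-methoxy chelates (13) until the acetic acid quench releases the two ketones and MeNHOMe. The closest known reaction type is the γ-acylation (vinylogous Claisen condensation) of lithium dienolates of 3-alkoxybut-2-enoates, here run as a Weinreb ketone synthesis with an extended enolate. No ring is closed and no stereocentre is created; the four ring stereocentres are spectators, and the E enoate geometry (ester cis to the new CH2) needed for lactonisation should be kept. γ- rather than α-attack is required and is secured by the fully substituted α-carbon of 12, which would have to become a congested quaternary centre, and by the open, more reactive terminus. Single addition at each carbonyl and the absence of crosstalk between the two arms (aldol or Dieckmann-type closure onto the neighbour) rest on the chelated tetrahedral intermediates, which keep both ketones masked until work-up. The tert-butyl esters are too hindered to be acylated, and keeping 11 in slight excess over LiN(iPr)2 leaves no free amide base to remove their α-protons or to fragment the N–OMe groups.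

Step 8
Reactants: 14 bis(keto enoate)
Product: 15 di-tert-butyl (1R,2S,3R,4S)-3,4-bis(4-methoxy-3-methyl-2-oxo-2H-pyran-6-yl)-3,4-dimethylcyclobutane-1,2-dicarboxylate (meso)
Conditions: 1,8-diazabicyclo[5.4.0]undec-7-ene (DBU), PhMe, 25 → 60 °C
Reagents that add atoms: none
Why: DBU enolises each ketone towards its doubly activated CH2 and the enolate oxygen attacks the cis-disposed methyl ester (6-exo-trig enol lactonisation with loss of methanol, the standard closure of 5-oxo-3-alkoxypent-2-enoates to 4-alkoxy-2-pyranones); any Z enoate can equilibrate through the same extended enolate, and the base is too weak to epimerise the ester α-carbons.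

Step 9
Reactants: 15 bis(pyranone) di-tert-butyl ester
Product: 16 (1R,2S,3R,4S)-3,4-bis(4-methoxy-3-methyl-2-oxo-2H-pyran-6-yl)-3,4-dimethylcyclobutane-1,2-dicarboxylic acid (CNP0574758.1; meso; acids cis to each other and to both methyl groups, pyranones on the opposite face)
Conditions: CF3CO2H, CH2Cl2, 0 → 25 °C
Reagents that add atoms: none
Why: Acidolysis of the tert-butyl esters by the E1 pathway (loss of 2-methylpropene) should leave the 4-methoxy-2-pyranones and the four stereocentres untouched, and without a dehydrating agent the cis-diacid should not close to its anhydride.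

Compound list
1 | maleic anhydride | O=C1OC(=O)C=C1 | starting material
2 | 2,3-dimethylmaleic anhydride | CC1=C(C)C(=O)OC1=O | starting material
3 | (1R,2S,3R,4S)-1,2-dimethylcyclobutane-1,2,3,4-tetracarboxylic 1,2:3,4-dianhydride (cis,anti,cis; meso; methyl groups on the face of the CH–CH anhydride) | O=C1OC(=O)[C@@]2(C)[C@@H]3C(=O)OC(=O)[C@@H]3[C@@]12C | intermediate
4 | 4-(tert-butoxycarbonyl)-2,3-dimethylcyclobutane-1,2,3-tricarboxylic acid 2,3-anhydride (racemic; relative configuration as in 3) | O=C1OC(=O)[C@@]2(C)[C@H](C(=O)OC(C)(C)C)[C@H](C(=O)O)[C@@]12C | intermediate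
5 | di-tert-butyl (1R,2S,3R,4S)-3,4-dimethylcyclobutane-1,2,3,4-tetracarboxylate 3,4-anhydride (meso) | O=C1OC(=O)[C@@]2(C)[C@H](C(=O)OC(C)(C)C)[C@H](C(=O)OC(C)(C)C)[C@@]12C | intermediate
6 | 2,3-bis(tert-butoxycarbonyl)-4-(methoxycarbonyl)-1,4-dimethylcyclobutane-1-carboxylic acid (racemic; relative configuration as in 5; not isolated) | COC(=O)[C@@]1(C)[C@H](C(=O)OC(C)(C)C)[C@H](C(=O)OC(C)(C)C)[C@@]1(C)C(=O)O | intermediate
7 | 1,2-di-tert-butyl 3,4-dimethyl (1R,2S,3R,4S)-3,4-dimethylcyclobutane-1,2,3,4-tetracarboxylate (meso) | COC(=O)[C@@]1(C)[C@H](C(=O)OC(C)(C)C)[C@H](C(=O)OC(C)(C)C)[C@@]1(C)C(=O)OC | intermediate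
8 | di-tert-butyl (1R,2S,3R,4S)-3,4-bis[methoxy(methyl)carbamoyl]-3,4-dimethylcyclobutane-1,2-dicarboxylate (meso) | CON(C)C(=O)[C@@]1(C)[C@H](C(=O)OC(C)(C)C)[C@H](C(=O)OC(C)(C)C)[C@@]1(C)C(=O)N(C)OC | intermediate
9 | methyl 2-methylacetoacetate (methyl 2-methyl-3-oxobutanoate) | CC(=O)C(C)C(=O)OC | starting material
10 | methyl 3,3-dimethoxy-2-methylbutanoate (not isolated) | COC(=O)C(C)C(C)(OC)OC | intermediate
11 | methyl (E)-3-methoxy-2-methylbut-2-enoate | COC(=O)/C(C)=C(/OC)C | intermediate
12 | lithium 1,3-dimethoxy-2-methylbuta-1,3-dien-1-olate (not isolated) | [Li+].[O-]C(OC)=C(C)C(=C)OC | intermediate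
13 | dilithium bis(alkoxide) of di-tert-butyl 3,4-bis{(3E)-1-hydroxy-3,5-dimethoxy-1-[methoxy(methyl)amino]-4-methyl-5-oxopent-3-en-1-yl}-3,4-dimethylcyclobutane-1,2-dicarboxylate (ring configuration as in 8; hemiaminal carbons unassigned; not isolated) | COC(=O)/C(C)=C(/OC)CC([O-])(N(C)OC)[C@@]1(C)[C@H](C(=O)OC(C)(C)C)[C@H](C(=O)OC(C)(C)C)[C@@]1(C)C([O-])(N(C)OC)C/C(OC)=C(C)\C(=O)OC.[Li+].[Li+] | intermediate
14 | di-tert-butyl (1R,2S,3R,4S)-3,4-bis[(3E)-3,5-dimethoxy-4-methyl-5-oxopent-3-enoyl]-3,4-dimethylcyclobutane-1,2-dicarboxylate (meso; C1 of each side chain is the ketone carbon) | COC(=O)/C(C)=C(/OC)CC(=O)[C@@]1(C)[C@H](C(=O)OC(C)(C)C)[C@H](C(=O)OC(C)(C)C)[C@@]1(C)C(=O)C/C(OC)=C(C)\C(=O)OC | intermediate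
15 | di-tert-butyl (1R,2S,3R,4S)-3,4-bis(4-methoxy-3-methyl-2-oxo-2H-pyran-6-yl)-3,4-dimethylcyclobutane-1,2-dicarboxylate (meso) | COc1cc([C@@]2(C)[C@H](C(=O)OC(C)(C)C)[C@H](C(=O)OC(C)(C)C)[C@@]2(C)c2cc(OC)c(C)c(=O)o2)oc(=O)c1C | intermediate
16 | (1R,2S,3R,4S)-3,4-bis(4-methoxy-3-methyl-2-oxo-2H-pyran-6-yl)-3,4-dimethylcyclobutane-1,2-dicarboxylic acid (meso) | COc1cc([C@@]2(C)[C@H](C(=O)O)[C@H](C(=O)O)[C@@]2(C)c2cc(OC)c(C)c(=O)o2)oc(=O)c1C | target

Total step count: 9
Longest linear sequence: 8 steps (steps 1, 2, 3, 4, 5, 7, 8, 9 from 1 and 2; step 6 is a one-step side branch)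

Three steps most likely to fail

Step 7. Addition of the stabilised dienolate to two neopentyl-type amide carbonyls may be slow. Competing processes could then take over: self-condensation of the dienolate, attack of the first tetrahedral alkoxide on the neighbouring amide, base-induced loss of formaldehyde from the N-methoxy groups, or epimerisation α to the esters. The fallback sets out from 8 and 9 and comes back at 15. Methyl 2-methylacetoacetate 9 is converted by NaH, then nBuLi (THF, 0 °C) into the sodium lithium dianion of methyl 2-methylacetoacetate F1, a harder and more reactive γ-nucleophile. This should acylate both amides of 8 (−78 → 0 °C, again through chelated tetrahedral intermediates) to give the bis(3,5-diketo ester) di-tert-butyl 3,4-bis(5-methoxy-4-methyl-3,5-dioxopentanoyl)-3,4-dimethylcyclobutane-1,2-dicarboxylate F2. DBU in PhMe should close both rings by enolate lactonisation to the bis(4-hydroxy-3-methyl-2-pyranone) di-tert-butyl ester F3. O-Methylation of the two 4-hydroxyl groups with Me2SO4 and K2CO3 in acetone should then give 15, so the methoxy groups are placed after, not before, ring closure.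

Step 5. Transamidation at the second hindered ester may stall at the mono-amide, and forcing it may begin to epimerise the CH centres. The fallback sets out from 5 and comes back at 8, introducing the two amides one after the other. The hindered anhydride of 5 is opened by MeNHOMe·HCl and K2CO3 in DMF (40 °C) to the potassium amide-carboxylate F4. Without acidification this is alkylated at oxygen with CF3CH2OSO2CF3 to the 2,2,2-trifluoroethyl ester F5, an activated ester made by alkylation and not by acyl activation. This more electrophilic ester should be displaced by ClMgN(OMe)Me (from MeNHOMe·HCl and iPrMgCl, THF, −20 °C) to give 8.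

Step 1. Homodimerisation of each anhydride competes with the cross-cycloaddition, which lowers the conversion to the mixed adduct and leaves three sparingly soluble dianhydrides to separate. The fallback sets out from 2 and comes back at 3. Anhydride 2 is irradiated (Pyrex, acetone as solvent and sensitiser) with an excess of 2,5-dihydrofuran, an alkene that neither absorbs nor dimerises, to give the cis,anti,cis adduct 6,7-dimethyl-3-oxabicyclo[3.2.0]heptane-6,7-dicarboxylic anhydride F6. Oxidation of the tetrahydrofuran ring with HNO3 (65%) and NH4VO3 (cat.) at 60 °C, the classical cleavage of tetrahydrofurans to succinic acids, should give the tetraacid (1R,2S,3R,4S)-1,2-dimethylcyclobutane-1,2,3,4-tetracarboxylic acid F7, the anhydride being hydrolysed on the way. Ac2O at 100 °C should then close both anhydrides to give 3.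

Further compounds
F1 | step 7 | lithium sodium 1-methoxy-2-methylbuta-1,3-diene-1,3-bis(olate) (dianion of methyl 2-methylacetoacetate) | C=C([O-])C(C)=C([O-])OC.[Na+].[Li+]
F2 | step 7 | di-tert-butyl (1R,2S,3R,4S)-3,4-bis(5-methoxy-4-methyl-3,5-dioxopentanoyl)-3,4-dimethylcyclobutane-1,2-dicarboxylate (side-chain CH(CH3) centres unassigned) | COC(=O)C(C)C(=O)CC(=O)[C@@]1(C)[C@H](C(=O)OC(C)(C)C)[C@H](C(=O)OC(C)(C)C)[C@@]1(C)C(=O)CC(=O)C(C)C(=O)OC
F3 | step 7 | di-tert-butyl (1R,2S,3R,4S)-3,4-bis(4-hydroxy-3-methyl-2-oxo-2H-pyran-6-yl)-3,4-dimethylcyclobutane-1,2-dicarboxylate | Oc1cc([C@@]2(C)[C@H](C(=O)OC(C)(C)C)[C@H](C(=O)OC(C)(C)C)[C@@]2(C)c2cc(O)c(C)c(=O)o2)oc(=O)c1C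
F4 | step 5 | potassium 2,3-bis(tert-butoxycarbonyl)-4-[methoxy(methyl)carbamoyl]-1,4-dimethylcyclobutane-1-carboxylate (racemic; relative configuration as in 5) | CON(C)C(=O)[C@@]1(C)[C@H](C(=O)OC(C)(C)C)[C@H](C(=O)OC(C)(C)C)[C@@]1(C)C(=O)[O-].[K+]
F5 | step 5 | 1,2-di-tert-butyl 3-(2,2,2-trifluoroethyl) 4-[methoxy(methyl)carbamoyl]-3,4-dimethylcyclobutane-1,2,3-tricarboxylate (racemic; relative configuration as in 5) | CON(C)C(=O)[C@@]1(C)[C@H](C(=O)OC(C)(C)C)[C@H](C(=O)OC(C)(C)C)[C@@]1(C)C(=O)OCC(F)(F)F
F6 | step 1 | cis,anti,cis-6,7-dimethyl-3-oxabicyclo[3.2.0]heptane-6,7-dicarboxylic anhydride (meso) | O=C1OC(=O)[C@@]2(C)[C@@H]3COC[C@@H]3[C@@]12C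
F7 | step 1 | (1R,2S,3R,4S)-1,2-dimethylcyclobutane-1,2,3,4-tetracarboxylic acid (meso) | OC(=O)[C@@]1(C)[C@H](C(=O)O)[C@H](C(=O)O)[C@@]1(C)C(=O)O
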